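The closed, stirred vessel takes starting material, reagent and protic impurity at one temperature, and its products are counted by the starting material they hold.

| setting | teal | red | Tuesday's | Friday's |
|---|---|---|---|---|
| starting material | 0.055 M | 0.055 M | 0.055 M | 0.055 M |
| reagent | 0.038 M | 0.069 M | 0.0830 M | 0.0550 M |
| protic impurity | 0.055 M | 0.055 M | 0.0550 M | 0.0550 M |
| remark | run made earlier | run made earlier |  |  |
| time |  |  | 80 min | 80 min |

| run | time / min | side product B / % | side product A / % | isomer of the product / % | target / % | starting material / % |
|---|---|---|---|---|---|---|
| teal | 15.0 | 42 | 27 | 9 | 5 | 0 |
| teal | 30.0 | 41 | 32 | 11 | 5 | 0 |
| teal | 40.0 | 38 | 28 | 7 | 2 | 0 |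
| teal | 60.0 | 40 | 29 | 12 | 4 | 1 |
| red | 5.00 | 33 | 24 | 6 | 14 | 3 |
| red | 10.0 | 37 | 26 | 10 | 14 | 0 |
| red | 25.0 | 36 | 26 | 15 | 9 | 0 |
| red | 60.0 | 34 | 26 | 18 | 9 | 0 |

(readings scatter by 1.5 percentage points)

- percent here means starting material units held: one side product B counts as two
- the numbers in the tables scatter with a standard deviation of 1.5 percentage points
- a reading or a percentage of target counts all its forms, free or not
- a reading of starting material is of its free form alone

* which of these there is most of at the end, counted by the starting material in it, Tuesday's (isomer of the product / side product B / target / side product A)
* which of these there is most of at the end, counted by the starting material in it, Friday's (isomer of the product / side product B / target / side product A)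
* how much there is at the end of the one of these that leads, in percent of the starting material charged: Tuesday's
* how much there is at the end of the one of these that leads, in percent of the starting material charged: Friday's

Is the asked time the end? Starting material reads 0% at 15.0 min in the teal run and 0% at 10.0 min in the red run. After those readings side product B shows no trend beyond the scatter in either run. So Tuesday's and Friday's are read later than that, and I treat 80 min as the end for side product B.

Which scale? Divide side product B by side product A, with a tie at one as the zero. The teal run gives 1.39. The red run, from 10.0 min on, gives 1.37. Pooled, the readings give 1.38. This is the lead ratio, side product B over side product A after conversion, a selectivity factor.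

Does reagent move it? Reagent went from 0.038 M to 0.069 M, and the ratio read from the two runs held.

And the weak spot? Both runs charge 0.055 M of starting material, so that charge is untested. But one side product B holds two starting material, so I assume two must meet, while side product A holds one. With reagent and protic impurity held, I then take the lead ratio to move in step with the starting material charged. Tuesday's and Friday's charge the same 0.055 M, so I carry it over unchanged to them.

How much side product B? It averages 40.2% in teal and 35.7% in red. A straight line in reagent gives 37.7% for Friday's. Beyond the red run, it gives 33.6% for Tuesday's.

Could the isomer overtake on Tuesday's? The same line through its last readings gives 20.7%, and side product A gets 24.3%. So on this reckoning side product B stays ahead on Tuesday's.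

The forecast names side product B for Tuesday's and side product B for Friday's, at 33% (28% to 37%) and 37% (33% to 40%), “so they seem to share a reagent-independent route”, and my figures stand 0.6 percentage points and 0.70 points above it.

The flask gives side product B on Tuesday's at 32.7%, and side product B on Friday's at 36.4%.

    starting material + reagent → target (k = 0.0680 /M/s)
    starting material → side product A (k = 0.00460 /s)
    2 starting material → side product B (k = 0.140 /M/s)
    starting material + target ⇌ idle adduct, settled at all times (K = 33.0 /M)
    starting material + protic impurity → quenched substrate (k = 0.0520 /M/s)
    target ⇌ isomer of the product (K = 2.90, k = 0.00150 /s)

Left ten times as long, Friday's still holds 36.4% of side product B. A further flask is like Friday's but charged with 0.014 M of starting material. Scaled to that charge, the lead ratio is 0.352, below the tie. That flask ends with 14.0% of side product B against 36.0% of side product A, a ratio of 0.389. With Friday's other charges and time, the two side products hold the same at 0.0400 M of starting material, where the scaled lead ratio reads 1.01.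

(All runs stem from a simulated flask with made-up constants; noise was put on by code.)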